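**Strategy.** The pyranone ring (O1, C2, C3, C4, C4a, C8a) is cut into an aryl aldehyde (O1=C2) and the enol silane of a 2′-fluoroacetophenone (C3–C4–C4a–C8a). The key step exploits the C4 ketone, flanked by C3 and by ring A (C4a, C8a), twice. As its enol silane it lets C3 add to the aldehyde under a chiral boron Lewis acid, which forms C2–C3 and sets (2S). It then activates the fluorine-bearing C8a ortho to it for SNAr by the new C2 oxygen, which forms O1–C8a in the same flask. The precursors are a MOM-protected, C-prenylated 2-fluoro-4,6-dioxygenated acetophenone enol silane and a MOM-protected benzaldehyde carrying the 1,1-dimethylallyl group.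

Key step: step 9

Remark: the target is the (2S)-flavanone (C2 is its only stereocentre); flavanone numbering is used throughout. The sense of induction of the boron catalyst in step 9 is assigned by analogy with simple aromatic aldehydes and would be confirmed on the first run; the (4S)-catalyst serves if the sense is the reverse.

**Step 1**
Reactants: 1 5-fluorobenzene-1,3-diol
Product: 2 1-fluoro-3,5-bis(methoxymethoxy)benzene
Conditions: NaH, MOMCl, DMF, 0 °C → rt
Reagents that add atoms: chloromethyl methyl ether, COCCl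
Why: Williamson-type O-alkylation of both phenoxides gives the bis-MOM acetal, which is stable to the organolithium and fluoride steps that follow.

**Step 2**
Reactants: 2 1-fluoro-3,5-bis(methoxymethoxy)benzene
Product: 3 2,4-dibromo-3-fluoro-1,5-bis(methoxymethoxy)benzene
Conditions: NBS (2.0 equiv), MeCN, 0 °C → rt
Reagents that add atoms: N-bromosuccinimide, O=C1CCC(=O)N1Br
Why: Electrophilic aromatic bromination takes place twice at the equivalent carbons para to one MOM-oxy group and ortho to the other, i.e. on both sides of fluorine, while the more hindered carbon between the two oxygens stays C–H.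

**Step 3**
Reactants: 3 2,4-dibromo-3-fluoro-1,5-bis(methoxymethoxy)benzene
Product: 5 2-bromo-3-fluoro-1,5-bis(methoxymethoxy)-4-(3-methylbut-2-en-1-yl)benzene, via aryllithium 4 (not isolated)
Conditions: n-BuLi (1.0 equiv), THF, −78 °C; CuBr·SMe2 (10 mol %), prenyl bromide, −78 → 0 °C
Reagents that add atoms: 1-bromo-3-methylbut-2-ene, CC(C)=CCBr
Why: Bromine–lithium exchange with one equivalent of n-BuLi stops at the mono-aryllithium (kept at −78 °C to avoid LiF loss), and copper-catalysed allylic substitution at the primary carbon of prenyl bromide (SN2) installs the future C8 prenyl group next to fluorine.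

**Step 4**
Reactants: 5 2-bromo-3-fluoro-1,5-bis(methoxymethoxy)-4-(3-methylbut-2-en-1-yl)benzene
Product: 8 1-[2-fluoro-4,6-bis(methoxymethoxy)-3-(3-methylbut-2-en-1-yl)phenyl]ethan-1-one, via aryllithium 6 (not isolated), via lithium hemiaminal 7 (not isolated)
Conditions: n-BuLi (1.05 equiv), THF, −78 °C; MeC(O)N(OMe)Me, −78 → −20 °C; AcOH quench
Reagents that add atoms: N-methoxy-N-methylacetamide, CC(=O)N(C)OC
Why: A second bromine–lithium exchange and acylation with the N-methoxy-N-methylamide give the methyl ketone only on quench, because the chelated tetrahedral adduct 7 prevents over-addition.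

**Step 5**
Reactants: 8 1-[2-fluoro-4,6-bis(methoxymethoxy)-3-(3-methylbut-2-en-1-yl)phenyl]ethan-1-one
Product: 10 {1-[2-fluoro-4,6-bis(methoxymethoxy)-3-(3-methylbut-2-en-1-yl)phenyl]ethenyl}oxy(trimethyl)silane, via lithium enolate 9 (not isolated)
Conditions: LiN(SiMe3)2, TMSCl, THF, −78 → 0 °C; pentane, filtration (no aqueous work-up)
Reagents that add atoms: chlorotrimethylsilane, C[Si](C)(C)Cl
Why: Kinetic deprotonation of the only enolisable position and O-silylation give the enol silane, which is used without aqueous work-up.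

**Step 6**
Reactants: 11 4-hydroxy-2-methoxybenzaldehyde
Product: 12 2-methoxy-4-[(3-methylbut-2-en-1-yl)oxy]benzaldehyde
Conditions: prenyl bromide, K2CO3, acetone, reflux
Reagents that add atoms: 1-bromo-3-methylbut-2-ene, CC(C)=CCBr
Why: Williamson etherification of the acidic para-formyl phenol at oxygen.

**Step 7**
Reactants: 12 2-methoxy-4-[(3-methylbut-2-en-1-yl)oxy]benzaldehyde
Product: 14 4-hydroxy-2-methoxy-5-(2-methylbut-3-en-2-yl)benzaldehyde, via ortho-dienone 13 (not isolated)
Conditions: EtOH/H2O (4:1), 130 °C, sealed tube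
Reagents that add atoms: none
Why: Aromatic Claisen [3,3] rearrangement transfers the allyl unit with inversion to the ortho carbon para to the methoxy group (C5), the other ortho carbon being flanked by two oxygens and the para position blocked by the formyl group, and dienone 13 tautomerises to the phenol; the aqueous medium accelerates the rearrangement so that the temperature stays below that of the abnormal Claisen pathway.

**Step 8**
Reactants: 14 4-hydroxy-2-methoxy-5-(2-methylbut-3-en-2-yl)benzaldehyde
Product: 15 2-methoxy-4-(methoxymethoxy)-5-(2-methylbut-3-en-2-yl)benzaldehyde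
Conditions: MOMCl, K2CO3, DMF, 0 °C → rt
Reagents that add atoms: chloromethyl methyl ether, COCCl
Why: O-Alkylation masks the acidic phenol, which would otherwise quench the Lewis acid catalyst and the alkoxide of the key step.

**Step 9**
Reactants: 10 {1-[2-fluoro-4,6-bis(methoxymethoxy)-3-(3-methylbut-2-en-1-yl)phenyl]ethenyl}oxy(trimethyl)silane; 15 2-methoxy-4-(methoxymethoxy)-5-(2-methylbut-3-en-2-yl)benzaldehyde
Product: 17 (2S)-5,7-bis(methoxymethoxy)-2-[2-methoxy-4-(methoxymethoxy)-5-(2-methylbut-3-en-2-yl)phenyl]-8-(3-methylbut-2-en-1-yl)-2,3-dihydro-4H-chromen-4-one, via silyl ether 16 (not isolated)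
Conditions: 10 (1.1 equiv), (4R)-2-butyl-4-(1H-indol-3-ylmethyl)-3-tosyl-1,3,2-oxazaborolidin-5-one (20 mol %), EtCN, −78 °C; then Bu4N[Ph3SiF2] (30 mol %), −40 → 0 °C; pH 7 buffer quench
Reagents that add atoms: none
Why: Proposed new method: the chiral oxazaborolidinone binds aldehyde 15 and enol silane 10 adds to its Si face (catalyst control, the aldehyde being achiral), and silyl transfer gives the (S)-β-silyloxy ketone 16, which forms C2–C3 and sets C2. Fluoride then unmasks the alkoxide, which attacks the fluorine-bearing ring carbon ortho to the ketone (6-exo-trig addition to the arene, giving an anionic σ-adduct stabilised as the C4 enolate), and loss of fluoride forms O1–C8a and closes the pyranone ring; the expelled fluoride desilylates the next molecule, so Me3SiF is the only coproduct. The closest known reactions are the Mukaiyama-aldol pathway of hetero-Diels–Alder annulations of aldehydes with 1-alkoxy-3-silyloxybutadienes to 2,3-dihydropyran-4-ones (the C4a=C8a bond of the arene and fluoride here take the parts of the enol ether double bond and the alkoxy leaving group) and the fluoride-catalysed SNAr of silyl ethers with activated aryl fluorides. The step needs ring closure to outrun retro-aldol cleavage and β-elimination of the aldolate, which would erode the ee or give the chalcone. Closure is favoured by the ortho acyl group, the fluoride leaving group, the two ring oxygens lying meta to the C–F carbon (no resonance deactivation), the six-membered transition state, the low temperature and the low standing alkoxide concentration under substoichiometric fluoride. The C2–O bond is not touched in the closure, so the configuration set in the aldol stage is carried into 17.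

**Step 10**
Reactants: 17 (2S)-5,7-bis(methoxymethoxy)-2-[2-methoxy-4-(methoxymethoxy)-5-(2-methylbut-3-en-2-yl)phenyl]-8-(3-methylbut-2-en-1-yl)-2,3-dihydro-4H-chromen-4-one
Product: 18 (2S)-5,7-dihydroxy-2-[4-hydroxy-2-methoxy-5-(2-methylbut-3-en-2-yl)phenyl]-8-(3-methylbut-2-en-1-yl)-2,3-dihydro-4H-chromen-4-one
Conditions: conc. HCl (cat.), MeOH, rt → 40 °C
Reagents that add atoms: none
Why: Acid-catalysed transacetalisation to methanol removes the three MOM groups; flavanones epimerise at C2 through base-mediated ring opening and not in dilute acid, and the low temperature should keep the two allyl-type side chains from cyclising onto their neighbouring phenols.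

**Compound list**
1 | 5-fluorobenzene-1,3-diol | Oc1cc(O)cc(F)c1 | starting material
2 | 1-fluoro-3,5-bis(methoxymethoxy)benzene | COCOc1cc(F)cc(OCOC)c1 | intermediate
3 | 2,4-dibromo-3-fluoro-1,5-bis(methoxymethoxy)benzene | COCOc1cc(OCOC)c(Br)c(F)c1Br | intermediate
4 | [3-bromo-2-fluoro-4,6-bis(methoxymethoxy)phenyl]lithium | [Li]c1c(F)c(Br)c(OCOC)cc1OCOC | intermediate (not isolated)
5 | 2-bromo-3-fluoro-1,5-bis(methoxymethoxy)-4-(3-methylbut-2-en-1-yl)benzene | COCOc1cc(OCOC)c(CC=C(C)C)c(F)c1Br | intermediate
6 | [2-fluoro-4,6-bis(methoxymethoxy)-3-(3-methylbut-2-en-1-yl)phenyl]lithium | [Li]c1c(F)c(CC=C(C)C)c(OCOC)cc1OCOC | intermediate (not isolated)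
7 | lithium 1-[2-fluoro-4,6-bis(methoxymethoxy)-3-(3-methylbut-2-en-1-yl)phenyl]-1-[methoxy(methyl)amino]ethan-1-olate (racemic) | CC(O[Li])(N(C)OC)c1c(F)c(CC=C(C)C)c(OCOC)cc1OCOC | intermediate (not isolated)
8 | 1-[2-fluoro-4,6-bis(methoxymethoxy)-3-(3-methylbut-2-en-1-yl)phenyl]ethan-1-one | CC(=O)c1c(F)c(CC=C(C)C)c(OCOC)cc1OCOC | intermediate
9 | lithium 1-[2-fluoro-4,6-bis(methoxymethoxy)-3-(3-methylbut-2-en-1-yl)phenyl]ethen-1-olate | C=C(O[Li])c1c(F)c(CC=C(C)C)c(OCOC)cc1OCOC | intermediate (not isolated)
10 | {1-[2-fluoro-4,6-bis(methoxymethoxy)-3-(3-methylbut-2-en-1-yl)phenyl]ethenyl}oxy(trimethyl)silane | C=C(O[Si](C)(C)C)c1c(F)c(CC=C(C)C)c(OCOC)cc1OCOC | intermediate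
11 | 4-hydroxy-2-methoxybenzaldehyde | COc1cc(O)ccc1C=O | starting material
12 | 2-methoxy-4-[(3-methylbut-2-en-1-yl)oxy]benzaldehyde | COc1cc(OCC=C(C)C)ccc1C=O | intermediate
13 | 6-methoxy-3-(2-methylbut-3-en-2-yl)-4-oxocyclohexa-1,5-diene-1-carbaldehyde (racemic ortho-dienone) | C=CC(C)(C)C1C=C(C=O)C(OC)=CC1=O | intermediate (not isolated)
14 | 4-hydroxy-2-methoxy-5-(2-methylbut-3-en-2-yl)benzaldehyde | C=CC(C)(C)c1cc(C=O)c(OC)cc1O | intermediate
15 | 2-methoxy-4-(methoxymethoxy)-5-(2-methylbut-3-en-2-yl)benzaldehyde | C=CC(C)(C)c1cc(C=O)c(OC)cc1OCOC | intermediate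
16 | (3S)-1-[2-fluoro-4,6-bis(methoxymethoxy)-3-(3-methylbut-2-en-1-yl)phenyl]-3-[2-methoxy-4-(methoxymethoxy)-5-(2-methylbut-3-en-2-yl)phenyl]-3-(trimethylsilyloxy)propan-1-one | C=CC(C)(C)c1cc([C@@H](O[Si](C)(C)C)CC(=O)c2c(F)c(CC=C(C)C)c(OCOC)cc2OCOC)c(OC)cc1OCOC | intermediate (not isolated)
17 | (2S)-5,7-bis(methoxymethoxy)-2-[2-methoxy-4-(methoxymethoxy)-5-(2-methylbut-3-en-2-yl)phenyl]-8-(3-methylbut-2-en-1-yl)-2,3-dihydro-4H-chromen-4-one | C=CC(C)(C)c1cc([C@@H]2CC(=O)c3c(OCOC)cc(OCOC)c(CC=C(C)C)c3O2)c(OC)cc1OCOC | intermediate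
18 | (2S)-5,7-dihydroxy-2-[4-hydroxy-2-methoxy-5-(2-methylbut-3-en-2-yl)phenyl]-8-(3-methylbut-2-en-1-yl)-2,3-dihydro-4H-chromen-4-one | C=CC(C)(C)c1cc([C@@H]2CC(=O)c3c(O)cc(O)c(CC=C(C)C)c3O2)c(OC)cc1O | target

**Step count.** Total: 10 steps. Longest linear sequence: 7 steps (steps 1–5, 9 and 10); the aldehyde branch is 3 steps (6–8).

**Steps most likely to fail**

1. Step 9. Retro-aldol cleavage or β-elimination of the aldolate may outrun the SNAr closure, or the boron catalyst may turn over poorly with the electron-rich aldehyde, so that ee or material is lost. Fallback with known chemistry: the ring is closed at O1–C2 by the classical chalcone route. It sets out from ketone 8 and aldehyde 15. Hydroxide exchanges the ring fluorine of 8 by SNAr (KOH, DMSO/H2O, 80 °C) to give 1-[2-hydroxy-4,6-bis(methoxymethoxy)-3-(3-methylbut-2-en-1-yl)phenyl]ethan-1-one F1. Claisen–Schmidt condensation of F1 with 15 (KOH, EtOH/H2O, rt) gives (2E)-1-[2-hydroxy-4,6-bis(methoxymethoxy)-3-(3-methylbut-2-en-1-yl)phenyl]-3-[2-methoxy-4-(methoxymethoxy)-5-(2-methylbut-3-en-2-yl)phenyl]prop-2-en-1-one F2. NaOAc in refluxing EtOH closes F2 by oxa-Michael addition to racemic 5,7-bis(methoxymethoxy)-2-[2-methoxy-4-(methoxymethoxy)-5-(2-methylbut-3-en-2-yl)phenyl]-8-(3-methylbut-2-en-1-yl)-2,3-dihydro-4H-chromen-4-one F3. Preparative HPLC on a chiral stationary phase then gives the (2S)-enantiomer, at which point the route is rejoined at 17.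

2. Step 7. The abnormal Claisen pathway, cyclisation of the new phenol onto the tertiary allyl group, or incomplete conversion of the acceptor-substituted ether may prevail. Fallback: the tertiary allyl group is introduced by cross-coupling. It sets out from 11. Bromination para to the methoxy group (NBS, MeCN, 0 °C) gives 5-bromo-4-hydroxy-2-methoxybenzaldehyde F4, and MOM protection (MOMCl, K2CO3, DMF) gives 5-bromo-2-methoxy-4-(methoxymethoxy)benzaldehyde F5. A γ-selective Suzuki–Miyaura coupling of F5 with 3-methylbut-2-en-1-ylboronic acid pinacol ester (Pd(OAc)2, a biaryl dialkylphosphine ligand of the type that favours the branched isomer, K3PO4, THF/H2O, 40 °C) gives 15 directly, so that 12–14 are bypassed.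

3. Step 3. Over-exchange to a dilithio species, LiF loss to an aryne, or SN2′ attack on prenyl bromide may compete. Fallback: mono-prenylation by Stille coupling. It sets out from 3, which is coupled with tributyl(3-methylbut-2-en-1-yl)stannane (1.0 equiv, Pd(PPh3)4, DMF, 90 °C); the mono-coupled bromide is more electron-rich and more hindered than 3 and should react more slowly, and the route is rejoined at 5.

**Further compounds**
F1 | step 9 | 1-[2-hydroxy-4,6-bis(methoxymethoxy)-3-(3-methylbut-2-en-1-yl)phenyl]ethan-1-one | CC(=O)c1c(O)c(CC=C(C)C)c(OCOC)cc1OCOC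
F2 | step 9 | (2E)-1-[2-hydroxy-4,6-bis(methoxymethoxy)-3-(3-methylbut-2-en-1-yl)phenyl]-3-[2-methoxy-4-(methoxymethoxy)-5-(2-methylbut-3-en-2-yl)phenyl]prop-2-en-1-one | C=CC(C)(C)c1cc(/C=C/C(=O)c2c(O)c(CC=C(C)C)c(OCOC)cc2OCOC)c(OC)cc1OCOC
F3 | step 9 | racemic 5,7-bis(methoxymethoxy)-2-[2-methoxy-4-(methoxymethoxy)-5-(2-methylbut-3-en-2-yl)phenyl]-8-(3-methylbut-2-en-1-yl)-2,3-dihydro-4H-chromen-4-one | C=CC(C)(C)c1cc(C2CC(=O)c3c(OCOC)cc(OCOC)c(CC=C(C)C)c3O2)c(OC)cc1OCOC
F4 | step 7 | 5-bromo-4-hydroxy-2-methoxybenzaldehyde | COc1cc(O)c(Br)cc1C=O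
F5 | step 7 | 5-bromo-2-methoxy-4-(methoxymethoxy)benzaldehyde | COCOc1cc(OC)c(C=O)cc1Br
F0 | step 3 | none | none
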